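The seven-membered ring of this daucane (C1, C5, C6, C7, C8, C9, C10; numbering below) holds a C8(CH3)=C9H unit flanked by the methylenes C7 and C10. Cutting C7–C8 and C9–C10 leaves an alkyne and the five-carbon chain C10–C1–C5–C6–C7. The key step is a rhodium-catalysed (5+2) cycloaddition: a vinylcyclopropane embedded in a bicyclo[3.1.0]hexane (C10 the cyclopropane methylene, C6=C7 the vinyl group) opens by strain release and takes up a silyl-capped propyne, forming both bonds and the hydroazulene in one operation. The silyl group steers regiochemistry and is removed later. C4, C5 and C6 are then set by oxidative transposition, epoxidation, reductive opening and directed reduction.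

Key step: step 9

Remark: bicyclic compounds are described with daucane numbering (C1 quaternary carbon with the angular methyl, C2 CH–O, C3 CH2, C4 carbinol carbon with isopropyl, C5 ring-fusion carbon, C6 CH–O, C7 CH2, C8 methyl-bearing alkene carbon, C9 alkene CH, C10 CH2, C14 the methyl carbon on C8); β is the face of the angular methyl, α the opposite face; compounds 1, 5, 11, 12 and 19 are taken as commercial.

Step 1
Reactants: 1 (S)-4-[(tert-butyldimethylsilyl)oxy]cyclopent-2-en-1-one
Product: 2 trans-4-[(tert-butyldimethylsilyl)oxy]-3-methyl-1-[(trimethylsilyl)oxy]cyclopent-1-ene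
Conditions: MeMgBr, CuBr·SMe2 (10 mol %), Me3SiCl, THF, −78 °C
Reagents that add atoms: methylmagnesium bromide (C[Mg]Br); chlorotrimethylsilane (C[Si](C)(C)Cl)
Why: Copper-catalysed conjugate addition with in situ silyl trapping should deliver methyl anti to the silyloxy group and lock the enolate as the C1–C2 silyl enol ether, which prevents β-elimination of the silyloxy group; the new methyl-bearing centre is erased in step 2.

Step 2
Reactants: 2 trans-4-[(tert-butyldimethylsilyl)oxy]-3-methyl-1-[(trimethylsilyl)oxy]cyclopent-1-ene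
Product: 3 (S)-4-[(tert-butyldimethylsilyl)oxy]-3-methylcyclopent-2-en-1-one
Conditions: Pd(OAc)2 (10 mol %), O2 (1 atm), DMSO, 25 °C
Reagents that add atoms: none
Why: Saegusa–Ito oxidation of the regiodefined silyl enol ether should re-form the enone with the methyl on the β-carbon; the silyloxy-bearing centre is not enolisable and is retained.

Step 3
Reactants: 3 (S)-4-[(tert-butyldimethylsilyl)oxy]-3-methylcyclopent-2-en-1-one
Product: 4 (S)-4-[(tert-butyldimethylsilyl)oxy]-2-iodo-3-methylcyclopent-2-en-1-one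
Conditions: I2, pyridine, CH2Cl2, 0 °C to rt
Reagents that add atoms: iodine ([I][I])
Why: α-Iodination of the enone by pyridine conjugate addition, iodination and elimination (a Baylis–Hillman-type sequence) is established for β-methyl cyclopentenones and touches no stereocentre.

Step 4
Reactants: 4 (S)-4-[(tert-butyldimethylsilyl)oxy]-2-iodo-3-methylcyclopent-2-en-1-one; 5 ethynyltrimethylsilane
Product: 6 (S)-4-[(tert-butyldimethylsilyl)oxy]-3-methyl-2-[(trimethylsilyl)ethynyl]cyclopent-2-en-1-one
Conditions: PdCl2(PPh3)2 (3 mol %), CuI (6 mol %), iPr2NH, THF, rt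
Reagents that add atoms: none
Why: Sonogashira coupling of an electron-poor α-iodoenone, a substrate class that undergoes oxidative addition readily; the silyl cap prevents alkyne homocoupling.

Step 5
Reactants: 6 (S)-4-[(tert-butyldimethylsilyl)oxy]-3-methyl-2-[(trimethylsilyl)ethynyl]cyclopent-2-en-1-one
Product: 7 (1S,4S)-4-[(tert-butyldimethylsilyl)oxy]-3-methyl-1-(propan-2-yl)-2-[(trimethylsilyl)ethynyl]cyclopent-2-en-1-ol (hydroxyl cis to the silyloxy group)
Conditions: iPrMgCl, CeCl3, THF, −78 °C; aq NH4Cl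
Reagents that add atoms: isopropylmagnesium chloride (CC(C)[Mg]Cl)
Why: Organocerium 1,2-addition suppresses enolisation, reduction and elimination, and the nucleophile should attack the carbonyl face anti to the silyloxy group, placing the tertiary hydroxyl cis to it; this provisional C4 centre only serves to direct step 6 and is erased in step 10.

Step 6
Reactants: 7 (1S,4S)-4-[(tert-butyldimethylsilyl)oxy]-3-methyl-1-(propan-2-yl)-2-[(trimethylsilyl)ethynyl]cyclopent-2-en-1-ol
Product: 8 4-[(tert-butyldimethylsilyl)oxy]-5-methyl-2-(propan-2-yl)-1-[(trimethylsilyl)ethynyl]bicyclo[3.1.0]hexan-2-ol (cyclopropane CH2, 2-hydroxyl and 4-silyloxy group on the same face)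
Conditions: Et2Zn, CH2I2, CH2Cl2, 0 °C to rt
Reagents that add atoms: diiodomethane (ICI)
Why: Hydroxyl-directed Simmons–Smith cyclopropanation: the zinc alkoxide delivers the methylene to its own face, so the cyclopropane CH2 (future C10) ends syn to the hydroxyl and to the cis silyloxy group, which fixes the C1 quaternary centre with the angular methyl anti to the C2 oxygen; the alkyne is inert to the zinc carbenoid.

Step 7
Reactants: 8 4-[(tert-butyldimethylsilyl)oxy]-5-methyl-2-(propan-2-yl)-1-[(trimethylsilyl)ethynyl]bicyclo[3.1.0]hexan-2-ol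
Product: 10 1-ethenyl-4-[(tert-butyldimethylsilyl)oxy]-5-methyl-2-(propan-2-yl)bicyclo[3.1.0]hexan-2-ol (same relative configuration as 8), via terminal alkyne 9 (not isolated)
Conditions: K2CO3, MeOH, rt; then 5% Pd/CaCO3 poisoned with Pb(OAc)2, quinoline, H2 (1 atm)
Reagents that add atoms: none
Why: Methanolysis of the alkynyl C–Si bond followed in the same flask by Lindlar semihydrogenation should stop at the alkene and leave the cyclopropane and all stereocentres untouched.

Step 8
Reactants: 11 prop-1-yn-1-ylmagnesium bromide; 12 benzyl(chloro)dimethylsilane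
Product: 13 benzyldimethyl(prop-1-yn-1-yl)silane
Conditions: THF, 0 °C to rt
Reagents that add atoms: none
Why: Nucleophilic substitution at silicon by an alkynyl Grignard reagent is routine.

Step 9
Reactants: 10 1-ethenyl-4-[(tert-butyldimethylsilyl)oxy]-5-methyl-2-(propan-2-yl)bicyclo[3.1.0]hexan-2-ol; 13 benzyldimethyl(prop-1-yn-1-yl)silane
Product: 14 9-(benzyldimethylsilyl)-2α-[(tert-butyldimethylsilyl)oxy]dauca-5,8-dien-4α-ol (4β-isopropyl, provisional C4 configuration; 1β-methyl; C5=C6 and C8=C9 alkenes)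
Conditions: [Rh(CO)2Cl]2 (5 mol %), ClCH2CH2Cl, 80 °C
Reagents that add atoms: none
Why: The monovalent rhodium catalyst inserts into the strained C5–C10 cyclopropane bond of 10 (the bond to the unsubstituted methylene, next to the vinyl-bearing carbon) to give a σ-alkyl/π-allyl rhodacycle, alkyne 13 then inserts at the allyl terminus C7, and reductive elimination joins C9 to C10. The closest known reaction type is the rhodium-catalysed intermolecular (5+2) cycloaddition of 1-substituted vinylcyclopropanes with alkynes, applied here to a cyclopropane fused to a cyclopentane. The seven-membered ring closes as a formal (5+2) cycloaddition, its last bond by C(sp2)–C(sp3) reductive elimination from an eight-membered rhodacycle, and it emerges fused to the existing cyclopentane along C1–C5. No new stereocentre is formed (C5 becomes sp2); C1 and C2 are carried over because none of their bonds to stereodefining groups is broken, and the provisional C4 centre is retained. The step needs regioselective alkyne insertion, which the bulky benzyldimethylsilyl group should secure by staying distal to the first-formed C7–C8 bond on the rhodium-bound carbon, so that the methyl-bearing carbon bonds to C7 and the silyl-bearing carbon to C10. It also needs cleavage of the cyclopropane C–CH2 bond and not the ring-fusion bond, which is secured because insertion next to quaternary C1 is hindered and would lead to a strained bridged ring with a bridgehead alkene.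

Step 10
Reactants: 14 9-(benzyldimethylsilyl)-2α-[(tert-butyldimethylsilyl)oxy]dauca-5,8-dien-4α-ol
Product: 15 9-(benzyldimethylsilyl)-2α-[(tert-butyldimethylsilyl)oxy]dauca-4,8-dien-6-one
Conditions: [C5H5NH][CrO3Cl], 4 Å molecular sieves, CH2Cl2, rt
Reagents that add atoms: none
Why: Babler–Dauben oxidative 1,3-transposition: the tertiary chromate ester shifts to C6 and is oxidised, which should give the C6 ketone conjugated to a tetrasubstituted C4=C5 alkene and erase the provisional C4 centre.

Step 11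
Reactants: 15 9-(benzyldimethylsilyl)-2α-[(tert-butyldimethylsilyl)oxy]dauca-4,8-dien-6-one
Product: 16 9-(benzyldimethylsilyl)-2α-[(tert-butyldimethylsilyl)oxy]-4β,5β-epoxydauc-8-en-6-one
Conditions: t-BuOOH, PhCH2NMe3OH (cat.), THF, 0 °C to rt
Reagents that add atoms: tert-butyl hydroperoxide (CC(C)(C)OO)
Why: Weitz–Scheffer nucleophilic epoxidation is selective for the enone over the electron-rich vinylsilane, and the peroxide anion should add to C4 from the β-face, anti to the α-disposed C10 methylene and C2 silyloxy group that flank the cyclopentene, which places oxygen β at C4 and C5; the bulky silyl group on C9 should disfavour migration of the C8=C9 alkene into conjugation.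

Step 12
Reactants: 16 9-(benzyldimethylsilyl)-2α-[(tert-butyldimethylsilyl)oxy]-4β,5β-epoxydauc-8-en-6-one
Product: 17 9-(benzyldimethylsilyl)-2α-[(tert-butyldimethylsilyl)oxy]-4β-hydroxy-5α-dauc-8-en-6-one (trans ring fusion)
Conditions: SmI2, THF–MeOH, −90 °C
Reagents that add atoms: none
Why: Reductive opening of the α,β-epoxy ketone with SmI2 cleaves only the C5–O bond, so the C4 tertiary alcohol keeps its β configuration, and protonation of the samarium enolate at C5 is expected to give the trans ring fusion (5α-H), the epimer in which isopropyl is cis to hydrogen and not to C6 and the hydroxyl can hydrogen-bond to the ketone.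

Step 13
Reactants: 17 9-(benzyldimethylsilyl)-2α-[(tert-butyldimethylsilyl)oxy]-4β-hydroxy-5α-dauc-8-en-6-one
Product: 18 9-(benzyldimethylsilyl)-2α-[(tert-butyldimethylsilyl)oxy]-5α-dauc-8-ene-4β,6α-diol
Conditions: Me4NBH(OAc)3, MeCN–AcOH, −30 °C
Reagents that add atoms: none
Why: Evans–Saksena reduction: the C4 β-hydroxyl exchanges onto boron and delivers hydride intramolecularly to the β-face of the C6 ketone through a six-membered transition state, which should give the anti-1,3-diol, that is the 6α-alcohol.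

Step 14
Reactants: 18 9-(benzyldimethylsilyl)-2α-[(tert-butyldimethylsilyl)oxy]-5α-dauc-8-ene-4β,6α-diol; 19 4-methoxybenzoyl chloride
Product: 20 9-(benzyldimethylsilyl)-2α-[(tert-butyldimethylsilyl)oxy]-4β-hydroxy-5α-dauc-8-en-6α-yl 4-methoxybenzoate
Conditions: DMAP, pyridine, CH2Cl2, 0 °C to rt
Reagents that add atoms: none
Why: DMAP-catalysed acylation should esterify the secondary C6 hydroxyl and leave the hindered tertiary C4 hydroxyl free.

Step 15
Reactants: 20 9-(benzyldimethylsilyl)-2α-[(tert-butyldimethylsilyl)oxy]-4β-hydroxy-5α-dauc-8-en-6α-yl 4-methoxybenzoate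
Product: 21 2α,4β-dihydroxy-5α-dauc-8-en-6α-yl 4-methoxybenzoate
Conditions: Bu4NF, THF, 0 to 40 °C
Reagents that add atoms: none
Why: Fluoride should cleave the silyl ether and, by attack at the benzyldimethylsilyl group with loss of toluene, activate the alkenyl C–Si bond for protodesilylation with retention of alkene position, which unveils the C8=C9 trisubstituted alkene and the C2 hydroxyl in one operation.

Step 16
Reactants: 21 2α,4β-dihydroxy-5α-dauc-8-en-6α-yl 4-methoxybenzoate
Product: 22 2α-acetoxy-4β-hydroxy-5α-dauc-8-en-6α-yl 4-methoxybenzoate (target)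
Conditions: Ac2O, DMAP (cat.), Et3N, CH2Cl2, rt
Reagents that add atoms: acetic anhydride (CC(=O)OC(C)=O)
Why: DMAP-catalysed acetylation should take place at the secondary C2 hydroxyl only, the tertiary C4 hydroxyl being too hindered under these conditions.

Compound list
1 | (S)-4-[(tert-butyldimethylsilyl)oxy]cyclopent-2-en-1-one | O=C1C=C[C@@H](O[Si](C)(C)C(C)(C)C)C1 | starting material
2 | trans-4-[(tert-butyldimethylsilyl)oxy]-3-methyl-1-[(trimethylsilyl)oxy]cyclopent-1-ene | C[Si](C)(C)OC1=C[C@H](C)[C@@H](O[Si](C)(C)C(C)(C)C)C1 | intermediate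
3 | (S)-4-[(tert-butyldimethylsilyl)oxy]-3-methylcyclopent-2-en-1-one | O=C1C=C(C)[C@@H](O[Si](C)(C)C(C)(C)C)C1 | intermediate
4 | (S)-4-[(tert-butyldimethylsilyl)oxy]-2-iodo-3-methylcyclopent-2-en-1-one | O=C1C(I)=C(C)[C@@H](O[Si](C)(C)C(C)(C)C)C1 | intermediate
5 | ethynyltrimethylsilane | C#C[Si](C)(C)C | starting material
6 | (S)-4-[(tert-butyldimethylsilyl)oxy]-3-methyl-2-[(trimethylsilyl)ethynyl]cyclopent-2-en-1-one | O=C1C(C#C[Si](C)(C)C)=C(C)[C@@H](O[Si](C)(C)C(C)(C)C)C1 | intermediate
7 | (1S,4S)-4-[(tert-butyldimethylsilyl)oxy]-3-methyl-1-(propan-2-yl)-2-[(trimethylsilyl)ethynyl]cyclopent-2-en-1-ol | C[Si](C)(C)C#CC1=C(C)[C@@H](O[Si](C)(C)C(C)(C)C)C[C@]1(O)C(C)C | intermediate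
8 | 4-[(tert-butyldimethylsilyl)oxy]-5-methyl-2-(propan-2-yl)-1-[(trimethylsilyl)ethynyl]bicyclo[3.1.0]hexan-2-ol (CH2, 2-OH and 4-OSi on one face) | C[Si](C)(C)C#C[C@]12C[C@@]1(C)[C@@H](O[Si](C)(C)C(C)(C)C)C[C@]2(O)C(C)C | intermediate
9 | 1-ethynyl-4-[(tert-butyldimethylsilyl)oxy]-5-methyl-2-(propan-2-yl)bicyclo[3.1.0]hexan-2-ol (same configuration as 8) | C#C[C@]12C[C@@]1(C)[C@@H](O[Si](C)(C)C(C)(C)C)C[C@]2(O)C(C)C | intermediate
10 | 1-ethenyl-4-[(tert-butyldimethylsilyl)oxy]-5-methyl-2-(propan-2-yl)bicyclo[3.1.0]hexan-2-ol (same configuration as 8) | C=C[C@]12C[C@@]1(C)[C@@H](O[Si](C)(C)C(C)(C)C)C[C@]2(O)C(C)C | intermediate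
11 | prop-1-yn-1-ylmagnesium bromide | CC#C[Mg]Br | starting material
12 | benzyl(chloro)dimethylsilane | C[Si](C)(Cl)Cc1ccccc1 | starting material
13 | benzyldimethyl(prop-1-yn-1-yl)silane | CC#C[Si](C)(C)Cc1ccccc1 | intermediate
14 | 9-(benzyldimethylsilyl)-2α-[(tert-butyldimethylsilyl)oxy]dauca-5,8-dien-4α-ol | CC(C)[C@@]1(O)C[C@H](O[Si](C)(C)C(C)(C)C)[C@]2(C)CC([Si](C)(C)Cc3ccccc3)=C(C)CC=C12 | intermediate
15 | 9-(benzyldimethylsilyl)-2α-[(tert-butyldimethylsilyl)oxy]dauca-4,8-dien-6-one | CC(C)C1=C2C(=O)CC(C)=C([Si](C)(C)Cc3ccccc3)C[C@@]2(C)[C@@H](O[Si](C)(C)C(C)(C)C)C1 | intermediate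
16 | 9-(benzyldimethylsilyl)-2α-[(tert-butyldimethylsilyl)oxy]-4β,5β-epoxydauc-8-en-6-one | CC(C)[C@@]12O[C@@]13C(=O)CC(C)=C([Si](C)(C)Cc4ccccc4)C[C@@]3(C)[C@@H](O[Si](C)(C)C(C)(C)C)C2 | intermediate
17 | 9-(benzyldimethylsilyl)-2α-[(tert-butyldimethylsilyl)oxy]-4β-hydroxy-5α-dauc-8-en-6-one | O=C1CC(C)=C([Si](C)(C)Cc3ccccc3)C[C@@]2(C)[C@@H](O[Si](C)(C)C(C)(C)C)C[C@@](O)(C(C)C)[C@H]12 | intermediate
18 | 9-(benzyldimethylsilyl)-2α-[(tert-butyldimethylsilyl)oxy]-5α-dauc-8-ene-4β,6α-diol | O[C@H]1CC(C)=C([Si](C)(C)Cc3ccccc3)C[C@@]2(C)[C@@H](O[Si](C)(C)C(C)(C)C)C[C@@](O)(C(C)C)[C@H]12 | intermediate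
19 | 4-methoxybenzoyl chloride | COc1ccc(C(Cl)=O)cc1 | starting material
20 | 9-(benzyldimethylsilyl)-2α-[(tert-butyldimethylsilyl)oxy]-4β-hydroxy-5α-dauc-8-en-6α-yl 4-methoxybenzoate | COc1ccc(C(=O)O[C@H]2CC(C)=C([Si](C)(C)Cc4ccccc4)C[C@@]3(C)[C@@H](O[Si](C)(C)C(C)(C)C)C[C@@](O)(C(C)C)[C@H]23)cc1 | intermediate
21 | 2α,4β-dihydroxy-5α-dauc-8-en-6α-yl 4-methoxybenzoate | COc1ccc(C(=O)O[C@H]2CC(C)=CC[C@@]3(C)[C@@H](O)C[C@@](O)(C(C)C)[C@H]23)cc1 | intermediate
22 | 2α-acetoxy-4β-hydroxy-5α-dauc-8-en-6α-yl 4-methoxybenzoate | COc1ccc(C(=O)O[C@H]2CC(C)=CC[C@@]3(C)[C@@H](OC(C)=O)C[C@@](O)(C(C)C)[C@H]23)cc1 | target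

Total step count: 16. Longest linear sequence: 15 steps (steps 1 to 7 and 9 to 16; step 8 prepares the alkyne partner).

The three steps most likely to fail are step 9, step 11 and step 12.

First, step 9 (key cycloaddition). The hindered internal silylalkyne may insert too slowly into the rhodacycle, so that isomerisation of the vinylcyclopropane or formation of the regioisomeric adduct competes. The fallback for step 9 sets out from 10 and runs the same cycloaddition with an electron-poor, polarised partner, methyl 3-(benzyldimethylsilyl)prop-2-ynoate F1, made from methyl propiolate by deprotonation with LiN(SiMe3)2 and silylation with 12. Ester and silyl group then reinforce each other (ester-bearing carbon to C7, silyl-bearing carbon to C10) and should give methyl 9-(benzyldimethylsilyl)-2α-[(tert-butyldimethylsilyl)oxy]-4α-hydroxydauca-5,8-dien-14-oate F2, the cycloadduct that carries CO2CH3 in place of the C8 methyl. Reduction with iBu2AlH should give 9-(benzyldimethylsilyl)-2α-[(tert-butyldimethylsilyl)oxy]dauca-5,8-diene-4α,14-diol F3, whose primary allylic hydroxyl is converted with MsCl and Et3N into 9-(benzyldimethylsilyl)-2α-[(tert-butyldimethylsilyl)oxy]-4α-hydroxydauca-5,8-dien-14-yl methanesulfonate F4. Displacement of the mesylate by hydride with LiEt3BH returns to 14.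

Second, step 11 (epoxidation). The peroxide anion may add too slowly to the hindered tetrasubstituted enone, so that base-mediated migration of the C8=C9 alkene into conjugation competes, or the facial selectivity may be poor. The fallback for step 11 sets out from 15: Luche reduction (NaBH4, CeCl3, MeOH, −78 °C) should deliver hydride anti to the angular methyl and give 9-(benzyldimethylsilyl)-2α-[(tert-butyldimethylsilyl)oxy]dauca-4,8-dien-6β-ol F5. Hydroxyl-directed epoxidation with VO(acac)2 and t-BuOOH, which should favour the allylic C4=C5 alkene over the homoallylic, silyl-bearing C8=C9 alkene, should give 9-(benzyldimethylsilyl)-2α-[(tert-butyldimethylsilyl)oxy]-4β,5β-epoxydauc-8-en-6β-ol F6, and Dess–Martin oxidation returns to 16.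

Third, step 12 (ring fusion). Kinetic protonation of the samarium enolate from the β-face, where samarium is held by the new C4 alkoxide, would give the cis ring fusion. The fallback for step 12 sets out from 16 and accepts the same opening as giving 9-(benzyldimethylsilyl)-2α-[(tert-butyldimethylsilyl)oxy]-4β-hydroxy-5β-dauc-8-en-6-one F7, the cis-fused epimer. Its tertiary hydroxyl is silylated with Me3SiOTf and 2,6-lutidine to block retro-aldol cleavage, giving 9-(benzyldimethylsilyl)-2α-[(tert-butyldimethylsilyl)oxy]-4β-[(trimethylsilyl)oxy]-5β-dauc-8-en-6-one F8. The C5 centre is then equilibrated through the enolate with DBU in CH2Cl2 to the trans-fused 9-(benzyldimethylsilyl)-2α-[(tert-butyldimethylsilyl)oxy]-4β-[(trimethylsilyl)oxy]-5α-dauc-8-en-6-one F9, and the trimethylsilyl ether is removed with citric acid in methanol, which returns to 17.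

Further compounds
F1 | step 9 | methyl 3-(benzyldimethylsilyl)prop-2-ynoate | COC(=O)C#C[Si](C)(C)Cc1ccccc1
F2 | step 9 | methyl 9-(benzyldimethylsilyl)-2α-[(tert-butyldimethylsilyl)oxy]-4α-hydroxydauca-5,8-dien-14-oate | CC(C)[C@@]1(O)C[C@H](O[Si](C)(C)C(C)(C)C)[C@]2(C)CC([Si](C)(C)Cc3ccccc3)=C(C(=O)OC)CC=C12
F3 | step 9 | 9-(benzyldimethylsilyl)-2α-[(tert-butyldimethylsilyl)oxy]dauca-5,8-diene-4α,14-diol | CC(C)[C@@]1(O)C[C@H](O[Si](C)(C)C(C)(C)C)[C@]2(C)CC([Si](C)(C)Cc3ccccc3)=C(CO)CC=C12
F4 | step 9 | 9-(benzyldimethylsilyl)-2α-[(tert-butyldimethylsilyl)oxy]-4α-hydroxydauca-5,8-dien-14-yl methanesulfonate | CC(C)[C@@]1(O)C[C@H](O[Si](C)(C)C(C)(C)C)[C@]2(C)CC([Si](C)(C)Cc3ccccc3)=C(COS(C)(=O)=O)CC=C12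
F5 | step 11 | 9-(benzyldimethylsilyl)-2α-[(tert-butyldimethylsilyl)oxy]dauca-4,8-dien-6β-ol | CC(C)C1=C2[C@H](O)CC(C)=C([Si](C)(C)Cc3ccccc3)C[C@@]2(C)[C@@H](O[Si](C)(C)C(C)(C)C)C1
F6 | step 11 | 9-(benzyldimethylsilyl)-2α-[(tert-butyldimethylsilyl)oxy]-4β,5β-epoxydauc-8-en-6β-ol | CC(C)[C@@]12O[C@@]13[C@H](O)CC(C)=C([Si](C)(C)Cc4ccccc4)C[C@@]3(C)[C@@H](O[Si](C)(C)C(C)(C)C)C2
F7 | step 12 | 9-(benzyldimethylsilyl)-2α-[(tert-butyldimethylsilyl)oxy]-4β-hydroxy-5β-dauc-8-en-6-one | O=C1CC(C)=C([Si](C)(C)Cc3ccccc3)C[C@@]2(C)[C@@H](O[Si](C)(C)C(C)(C)C)C[C@@](O)(C(C)C)[C@@H]12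
F8 | step 12 | 9-(benzyldimethylsilyl)-2α-[(tert-butyldimethylsilyl)oxy]-4β-[(trimethylsilyl)oxy]-5β-dauc-8-en-6-one | O=C1CC(C)=C([Si](C)(C)Cc3ccccc3)C[C@@]2(C)[C@@H](O[Si](C)(C)C(C)(C)C)C[C@@](O[Si](C)(C)C)(C(C)C)[C@@H]12
F9 | step 12 | 9-(benzyldimethylsilyl)-2α-[(tert-butyldimethylsilyl)oxy]-4β-[(trimethylsilyl)oxy]-5α-dauc-8-en-6-one | O=C1CC(C)=C([Si](C)(C)Cc3ccccc3)C[C@@]2(C)[C@@H](O[Si](C)(C)C(C)(C)C)C[C@@](O[Si](C)(C)C)(C(C)C)[C@H]12
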